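**Retrosynthetic overview**
- The target is (−)-epicatechin-(4β→8)-(+)-taxifolin. The one strategic cut is the C4(upper)–C8(lower) interflavan bond, made as the plant is thought to make it: a 2,3-cis-leucocyanidin loses water to its C4 quinone methide/carbocation, which free taxifolin captures as the starter unit, with no protecting group on either partner in the bond-forming event.
- The 2,3-cis-leucocyanidin comes from (−)-epicatechin (1) by C4 oxygenation, for which the phenols are masked as benzyl ethers. (+)-Taxifolin (2) is used as bought.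
- Ring order: no ring is built. Rings A, C and B of the upper unit arrive in 1, and rings D, F and E of the lower unit arrive in 2. The only ring event is the dearomatisation of ring A to the quinone methide and its rearomatisation on C–C bond formation.
- Stereochemistry: C2 and C3 of both units come from the chiral pool. The one new centre, C4 (R, 4β), is set in the coupling by attack anti to the 3-OH.

Assumption: the SMILES is read as a (2R,3R,4R) flavan-3-ol unit joined through C4 to C8 of (2R,3R)-taxifolin, and 1 and 2 are taken as inexpensive commercial flavonoids.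

**Step 1**
Reactants: 1 (−)-epicatechin
Product: 3 tetra-O-benzyl-(−)-epicatechin [(2R,3R)-5,7,3',4'-tetrakis(benzyloxy)flavan-3-ol]
Conditions: BnBr (4.4 equiv), K2CO3 (4.6 equiv), DMF, 0 °C to rt, Ar, 16 h
Reagents that add atoms: benzyl bromide, BrCc1ccccc1
Why: Williamson ether synthesis in which K2CO3 deprotonates only the four phenols (not the secondary 3-OH), while low temperature and argon suppress C-benzylation and base-induced C2 epimerisation, so C2 and C3 are untouched.

**Step 2**
Reactants: 3 tetra-O-benzyl-(−)-epicatechin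
Product: 5 4β-hydroxy-tetra-O-benzylepicatechin [(2R,3R,4S)-5,7,3',4'-tetrakis(benzyloxy)flavan-3,4-diol], via C4 benzylic cation 4 (not isolated)
Conditions: DDQ (1.6 equiv), CH2Cl2–H2O (20:1), 0 °C to rt, 1.5 h
Reagents that add atoms: water, O
Why: DDQ benzylic oxidation, in which hydride abstraction from C4 gives a cation stabilised by the 5,7-dialkoxy ring A and water adds anti to the axial 3-OH to give the 4β-alcohol (4S); C2 and C3 are untouched, and the C4 configuration is not critical because C4 is re-ionised in step 3.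

**Step 3**
Reactants: 5 4β-hydroxy-tetra-O-benzylepicatechin, 2 (+)-taxifolin (10 equiv, excess recovered)
Product: 8 (−)-epicatechin-(4β→8)-(+)-taxifolin (target), via 2,3-cis-leucocyanidin 6 (not isolated), via ring A quinone methide 7 (not isolated)
Conditions: H2 (1 atm), Pd(OH)2/C, THF–H2O (9:1), rt, 2 h; filter under Ar; add over 6 h to 2 in degassed NaOAc/AcOH buffer (pH 5.0)–EtOH (1:1), 35 °C, 24 h, dark; Sephadex LH-20, then RP-HPLC
Reagents that add atoms: none
Why: Proposed new method: neutral hydrogenolysis cleaves the four aryl benzyl ethers much faster than the free benzylic C4–OH and unmasks leucocyanidin 6, which at pH 5 loses water to quinone methide 7 (protonated form: the C4 carbocation) as the extension unit does in proanthocyanidin biosynthesis, and taxifolin (7-OH pKa about 7, so a far larger phenolate fraction than the ring A phenols of 6, and kept in tenfold excess by slow addition of 6) attacks C4 through C8 from the β-face anti to the axial 3-OH to set C4 as R (3,4-trans, the usual outcome for epicatechin C4 cations), the closest known reaction type being the biomimetic acid-promoted flavan-3,4-diol plus flavan-3-ol condensation (a Friedel–Crafts-type quinone methide capture) that gives procyanidins B3 and B6.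

**Compound list**
1 | (−)-epicatechin, (2R,3R)-2-(3,4-dihydroxyphenyl)chromane-3,5,7-triol | C1c2c(O)cc(O)cc2O[C@H](c2ccc(O)c(O)c2)[C@@H]1O | starting material
2 | (+)-taxifolin, (2R,3R)-2-(3,4-dihydroxyphenyl)-3,5,7-trihydroxychroman-4-one | O=C1c2c(O)cc(O)cc2O[C@H](c2ccc(O)c(O)c2)[C@H]1O | starting material
3 | tetra-O-benzyl-(−)-epicatechin, (2R,3R)-5,7-bis(benzyloxy)-2-[3,4-bis(benzyloxy)phenyl]chroman-3-ol | C1c2c(OCc3ccccc3)cc(OCc3ccccc3)cc2O[C@H](c2ccc(OCc3ccccc3)c(OCc3ccccc3)c2)[C@@H]1O | intermediate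
4 | C4 benzylic cation of 3, (2R,3R) | [CH+]1c2c(OCc3ccccc3)cc(OCc3ccccc3)cc2O[C@H](c2ccc(OCc3ccccc3)c(OCc3ccccc3)c2)[C@@H]1O | intermediate
5 | 4β-hydroxy-tetra-O-benzylepicatechin, (2R,3R,4S)-5,7-bis(benzyloxy)-2-[3,4-bis(benzyloxy)phenyl]chromane-3,4-diol | O[C@H]1c2c(OCc3ccccc3)cc(OCc3ccccc3)cc2O[C@H](c2ccc(OCc3ccccc3)c(OCc3ccccc3)c2)[C@@H]1O | intermediate
6 | 2,3-cis-3,4-trans-leucocyanidin (epicatechin-4β-ol), (2R,3R,4S)-2-(3,4-dihydroxyphenyl)chromane-3,4,5,7-tetrol | O[C@H]1c2c(O)cc(O)cc2O[C@H](c2ccc(O)c(O)c2)[C@@H]1O | intermediate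
7 | ring A quinone methide, (2R,3R)-2-(3,4-dihydroxyphenyl)-3,5-dihydroxy-2,3-dihydro-7H-chromen-7-one | O=C1C=C(O)C2=C[C@@H](O)[C@@H](c3ccc(O)c(O)c3)OC2=C1 | intermediate
8 | (−)-epicatechin-(4β→8)-(+)-taxifolin, (2R,3R)-2-(3,4-dihydroxyphenyl)-8-[(2R,3R,4R)-2-(3,4-dihydroxyphenyl)-3,5,7-trihydroxychroman-4-yl]-3,5,7-trihydroxychroman-4-one | O=C1c2c(O)cc(O)c([C@H]3c4c(O)cc(O)cc4O[C@H](c4ccc(O)c(O)c4)[C@@H]3O)c2O[C@H](c2ccc(O)c(O)c2)[C@H]1O | target

**Step count**
Total: 3 steps. Longest linear sequence: 3 steps (1 → 3 → 5 → 8); 2 enters in step 3 as purchased.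

**Steps most likely to fail, with fallbacks**

Step 3 (most likely). The risks are self-condensation of 6 instead of capture by the weakly nucleophilic taxifolin, formation of the 4→6 regioisomer (to be separated by HPLC and told apart by HMBC), and partial hydrogenolysis of the C4–OH. The fallback sets out from 5 and comes back at 8. It makes the C–C bond with a nucleophile of proven reactivity and C8 selectivity and introduces the lower-unit carbonyl afterwards. Compound 5 is coupled (TMSOTf cat., CH2Cl2, −78 °C) with 4 equiv of 5,7,3',4'-tetra-O-benzyl-(+)-catechin F1 (from commercial (+)-catechin, BnBr, K2CO3, DMF) to give octa-O-benzylprocyanidin B1 F2. DDQ in CH2Cl2–H2O then oxidises the only benzylic CH2 left, C4 of the lower unit, to the 4-hydroxy octa-O-benzyl dimer F3; the upper C4–H is a hindered methine and is expected to be spared. Activated MnO2 (CH2Cl2) takes this benzylic alcohol, and not the two non-benzylic 3-OH groups, to the ketone octa-O-benzyl-epicatechin-(4β→8)-taxifolin F4. H2, Pd(OH)2/C (THF–MeOH) then gives 8.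

Step 2. The risks are over-oxidation of 5 to the flavan-4-one and loss of the acid-labile diol on silica. The fallback sets out from 3 and comes back at 7. It changes the leaving group from hydroxyl to a glycol ether that cannot be over-oxidised and is purified at the protected stage. DDQ with ethylene glycol (CH2Cl2, rt) gives 4β-(2-hydroxyethoxy)-tetra-O-benzylepicatechin F5. Hydrogenolysis (H2, Pd(OH)2/C, THF–H2O) gives 4β-(2-hydroxyethoxy)epicatechin F6. This is ionised in the taxifolin solution at about pH 3.5 to the same quinone methide 7 and goes on to 8.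

Step 1. The risks are C-benzylation of the phloroglucinol ring, 3-O-benzylation and C2 epimerisation. The fallback sets out from 1 and comes back at 3. It releases the phenoxides one at a time from acetates instead of deprotonating free phenols. Ac2O/pyridine gives (−)-epicatechin pentaacetate F7. BnCl and NaH in DMF containing 4–5 equiv of water at 0 °C cleave the four aryl acetates and benzylate each phenoxide as it forms, leaving the alkyl acetate, to give 3-O-acetyl-tetra-O-benzylepicatechin F8. K2CO3 in MeOH–THF removes the 3-acetate to give 3.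

**Further compounds**
F1 | step 3 | 5,7,3',4'-tetra-O-benzyl-(+)-catechin, (2R,3S) | C1c2c(OCc3ccccc3)cc(OCc3ccccc3)cc2O[C@H](c2ccc(OCc3ccccc3)c(OCc3ccccc3)c2)[C@H]1O
F2 | step 3 | octa-O-benzylprocyanidin B1, tetra-O-benzylepicatechin-(4β→8)-tetra-O-benzylcatechin | C1c2c(OCc3ccccc3)cc(OCc3ccccc3)c([C@H]3c4c(OCc5ccccc5)cc(OCc5ccccc5)cc4O[C@H](c4ccc(OCc5ccccc5)c(OCc5ccccc5)c4)[C@@H]3O)c2O[C@H](c2ccc(OCc3ccccc3)c(OCc3ccccc3)c2)[C@H]1O
F3 | step 3 | 4-hydroxy octa-O-benzyl dimer, (4S)-hydroxyl at C4 of the lower unit of F2 | O[C@H]1c2c(OCc3ccccc3)cc(OCc3ccccc3)c([C@H]3c4c(OCc5ccccc5)cc(OCc5ccccc5)cc4O[C@H](c4ccc(OCc5ccccc5)c(OCc5ccccc5)c4)[C@@H]3O)c2O[C@H](c2ccc(OCc3ccccc3)c(OCc3ccccc3)c2)[C@H]1O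
F4 | step 3 | octa-O-benzyl-epicatechin-(4β→8)-taxifolin | O=C1c2c(OCc3ccccc3)cc(OCc3ccccc3)c([C@H]3c4c(OCc5ccccc5)cc(OCc5ccccc5)cc4O[C@H](c4ccc(OCc5ccccc5)c(OCc5ccccc5)c4)[C@@H]3O)c2O[C@H](c2ccc(OCc3ccccc3)c(OCc3ccccc3)c2)[C@H]1O
F5 | step 2 | 4β-(2-hydroxyethoxy)-tetra-O-benzylepicatechin, (2R,3R,4S) | OCCO[C@H]1c2c(OCc3ccccc3)cc(OCc3ccccc3)cc2O[C@H](c2ccc(OCc3ccccc3)c(OCc3ccccc3)c2)[C@@H]1O
F6 | step 2 | 4β-(2-hydroxyethoxy)epicatechin, (2R,3R,4S) | OCCO[C@H]1c2c(O)cc(O)cc2O[C@H](c2ccc(O)c(O)c2)[C@@H]1O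
F7 | step 1 | (−)-epicatechin pentaacetate, (2R,3R) | C1c2c(OC(C)=O)cc(OC(C)=O)cc2O[C@H](c2ccc(OC(C)=O)c(OC(C)=O)c2)[C@@H]1OC(C)=O
F8 | step 1 | 3-O-acetyl-tetra-O-benzylepicatechin, (2R,3R) | C1c2c(OCc3ccccc3)cc(OCc3ccccc3)cc2O[C@H](c2ccc(OCc3ccccc3)c(OCc3ccccc3)c2)[C@@H]1OC(C)=O
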